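**Plan**
- Ring numbering used below: cyclohexene C1 (sp2 carbon bearing CH3), C2 (=CH), C3 (CH–aryl), C4 (quaternary), C5, C6. The retrosynthesis cuts first both pyranone rings (each coumarin back to a 2,6-dimethoxyphenyl group), then the vinyl–aryl bond of the styryl arm (back to an ethynyl group on C4), then C2–C3 and C5–C6 together, and last C3–C4 (alkynyl epoxide plus aryl aldehyde).
- Enabling feature: C3 is benzylic to an aryl carbon flanked by two oxygens and has no β-hydrogen, because its only sp3 neighbour C4 is quaternary. C5 is a CH2 on that same carbon, so C3–C4–C5 is a 1,3-dielectrophile at the 1,3-diol level. C6–C1(CH3)=C2 is a 2-methylallyl unit that a 1-silylallyl metal delivers as a carbanion at C6 and a vinylsilane at C2.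
- Forward order: chiral epoxide, then alkynyl 1,3-diol (C3–C4), then triflate/silyl ether, then a one-flask annulation that closes the cyclohexene, then alkyne to (E)-styryl, then both coumarin rings closed together.
- Stereochemistry: C4 comes from (R)-2-methylglycidol by chirality transfer through an allenylindium. C3 is set in the annulation by 1,3-allylic strain (the ethynyl group eclipses the aryl, the tether attacks from its own face, so aryl ends cis to the future styryl arm). The (E)-alkene comes from syn-hydrozirconation.

Key step: step 5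

Remark: the benzylic carbinol configuration in 6, 7, 8 and 11 is of no consequence, because that carbon is ionised in step 5; it is written as (R) for definiteness.

Step 1
Reactants: 1 (R)-(2-methyloxiran-2-yl)methanol
Product: 2 (S)-2-methyloxirane-2-carbaldehyde
Conditions: TEMPO (10 mol %), PhI(OAc)2, CH2Cl2, 0 °C to rt; used as a solution
Reagents that add atoms: none
Why: Nitroxyl-catalysed oxidation of a primary alcohol to the aldehyde runs under neutral conditions that should leave the epoxide intact, and the stereocentre has no α-hydrogen and cannot epimerise.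

Step 2
Reactants: 2 (S)-2-methyloxirane-2-carbaldehyde
Product: 3 (R)-2-ethynyl-2-methyloxirane
Conditions: dimethyl (1-diazo-2-oxopropyl)phosphonate, K2CO3, MeOH, 0 °C to rt
Reagents that add atoms: dimethyl (1-diazo-2-oxopropyl)phosphonate, COP(=O)(OC)C(=[N+]=[N-])C(C)=O
Why: The Ohira–Bestmann (Seyferth–Gilbert) homologation should convert the non-enolisable aldehyde into the terminal alkyne under mild conditions without touching the stereocentre.

Step 3
Reactants: 3 (R)-2-ethynyl-2-methyloxirane; 4 2,6-dimethoxybenzaldehyde
Product: 6 (1R,2S)-1-(2,6-dimethoxyphenyl)-2-ethynyl-2-methylpropane-1,3-diol, via allenylindium alkoxide 5 (not isolated)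
Conditions: Pd(PPh3)4 (5 mol %), InI (1.3 equiv), THF/HMPA 4:1, rt
Reagents that add atoms: none
Why: In this palladium/indium-mediated carbonyl propargylation, zerovalent palladium should open the alkynyl epoxide anti-SN2′, transmetalation should give allenylindium 5, and syn-SE2′ addition of 5 to 4 through a closed transition state should form the quaternary carbon with net inversion, so the epoxide stereocentre is relayed (expected 2S; if the sense proved opposite, the enantiomer of 1 would be used).

Step 4
Reactants: 6 (1R,2S)-1-(2,6-dimethoxyphenyl)-2-ethynyl-2-methylpropane-1,3-diol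
Product: 8 (2S,3R)-3-(2,6-dimethoxyphenyl)-2-ethynyl-2-methyl-3-[(triethylsilyl)oxy]propyl trifluoromethanesulfonate, via hydroxy triflate 7 (not isolated)
Conditions: Tf2O (1.05 equiv), 2,6-lutidine, CH2Cl2, −78 °C; then Et3SiOTf, −78 to −30 °C
Reagents that add atoms: trifluoromethanesulfonic anhydride, O=S(=O)(OS(=O)(=O)C(F)(F)F)C(F)(F)F; triethylsilyl trifluoromethanesulfonate, CC[Si](CC)(CC)OS(=O)(=O)C(F)(F)F
Why: The primary neopentyl hydroxyl should be triflated first at −78 °C and the hindered benzylic hydroxyl silylated next in the same flask (standard sulfonylation and silylation), which gives a triflate that cannot eliminate and a benzylic ether that is stable to base but ionisable by acid.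

Step 5
Reactants: 8 (2S,3R)-3-(2,6-dimethoxyphenyl)-2-ethynyl-2-methyl-3-[(triethylsilyl)oxy]propyl trifluoromethanesulfonate; 9 trimethyl(2-methylprop-2-en-1-yl)silane
Product: 12 2-[(1R,6S)-6-ethynyl-3,6-dimethylcyclohex-2-en-1-yl]-1,3-dimethoxybenzene, via silylallyl Grignard reagent 10 (not isolated), via open-chain vinylsilane 11 (not isolated)
Conditions: 9, s-BuLi, TMEDA, THF, −78 to −30 °C, then MgBr2·OEt2 (gives 10, 2.2 equiv); 8, Li2CuCl4 (5 mol %), −78 to −20 °C; then CH2Cl2, CF3CO2H (excess), −78 to −10 °C, NaHCO3 quench at −10 °C
Reagents that add atoms: none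
Why: Under copper catalysis 10 should couple through its silicon-remote CH2 terminus with the neopentyl triflate (SN2 at C5, forming C5–C6) to give 11 (one further equivalent of 10 is used up by the alkyne C–H), and trifluoroacetic acid should then ionise the benzylic silyl ether to a 2,6-dimethoxybenzyl cation at C3 that is captured by the vinylsilane at its silicon-bearing carbon (forming C2–C3), after which the tertiary β-silyl cation at C1 loses silicon and so fixes the double bond at C1=C2. The closest known reaction types are the copper-catalysed coupling of Grignard reagents with primary alkyl triflates, the γ-alkylation of 1-silylallyl metals and the vinylsilane-terminated cationic cyclisation. The ring closes in the 6-endo-trig mode with respect to the vinylsilane through a chair transition state. The new stereocentre C3 is controlled by 1,3-allylic strain in the cation: the slim ethynyl group eclipses the aryl–C3 bond, methyl and the C5 tether lie on opposite faces, and the tethered nucleophile can attack only from the face of C5, so the aryl group ends equatorial and cis to the axial ethynyl group. The step needs γ- over α-coupling (secured by the hindered electrophile and by silicon on the other terminus), a cation that neither eliminates nor rearranges (C3 has no β-hydrogen because C4 is quaternary, and the alkynyl group does not participate) and endo over exo closure (only endo attack gives a tertiary β-silyl cation). Both vinylsilane geometries should converge on the same cyclohexene, because the ring dictates the cis double bond.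

Step 6
Reactants: 12 2-[(1R,6S)-6-ethynyl-3,6-dimethylcyclohex-2-en-1-yl]-1,3-dimethoxybenzene; 13 2-iodo-1,3-dimethoxybenzene
Product: 15 2-{(1R,6R)-6-[(E)-2-(2,6-dimethoxyphenyl)ethenyl]-3,6-dimethylcyclohex-2-en-1-yl}-1,3-dimethoxybenzene, via alkenylzirconocene 14 (not isolated)
Conditions: Cp2Zr(H)Cl (1.3 equiv), THF, rt; then 13, Pd(PPh3)4 (5 mol %), ZnCl2 (20 mol %), THF, 50 °C
Reagents that add atoms: none
Why: syn-Hydrozirconation of the terminal alkyne should place zirconium on the unhindered terminus, and the palladium-catalysed Negishi-type coupling of 14 with 13 proceeds with retention, so the (E)-styryl arm should form without touching the trisubstituted ring alkene.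

Step 7
Reactants: 15 2-{(1R,6R)-6-[(E)-2-(2,6-dimethoxyphenyl)ethenyl]-3,6-dimethylcyclohex-2-en-1-yl}-1,3-dimethoxybenzene
Product: 16 2-{(E)-2-[(1R,2R)-2-(2-hydroxy-6-methoxyphenyl)-1,4-dimethylcyclohex-3-en-1-yl]ethenyl}-3-methoxyphenol
Conditions: NaSEt (8 equiv), DMF, 130 °C; cold 1 M HCl work-up
Reagents that add atoms: none
Why: Thiolate demethylation (SN2 at methyl) should remove one methyl group from each 2,6-dimethoxyphenyl ring and then stop, because the phenoxide formed deactivates the second ether of the same ring; either methoxy group of a ring gives the same product.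

Step 8
Reactants: 16 2-{(E)-2-[(1R,2R)-2-(2-hydroxy-6-methoxyphenyl)-1,4-dimethylcyclohex-3-en-1-yl]ethenyl}-3-methoxyphenol
Product: 17 3-{(E)-2-[(1R,2R)-2-(3-formyl-2-hydroxy-6-methoxyphenyl)-1,4-dimethylcyclohex-3-en-1-yl]ethenyl}-2-hydroxy-4-methoxybenzaldehyde
Conditions: MgCl2, Et3N, (CH2O)n, MeCN, reflux; cold 1 M HCl work-up
Reagents that add atoms: formaldehyde (from paraformaldehyde), C=O
Why: Magnesium-mediated ortho-formylation of phenols delivers formaldehyde inside the magnesium phenoxide chelate only ortho to the hydroxyl, and the single free ortho position of each ring is the carbon that becomes C4a of the coumarin.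

Step 9
Reactants: 17 3-{(E)-2-[(1R,2R)-2-(3-formyl-2-hydroxy-6-methoxyphenyl)-1,4-dimethylcyclohex-3-en-1-yl]ethenyl}-2-hydroxy-4-methoxybenzaldehyde
Product: 18 7-methoxy-8-{(E)-2-[(1R,2R)-2-(7-methoxy-2-oxo-2H-chromen-8-yl)-1,4-dimethylcyclohex-3-en-1-yl]ethenyl}-2H-chromen-2-one
Conditions: Ph3P=C=C=O (2.4 equiv), toluene, 110 °C
Reagents that add atoms: (triphenylphosphoranylidene)ketene, O=C=C=P(c1ccccc1)(c1ccccc1)c1ccccc1
Why: Each phenol should add to the ketene to give an aryl ester ylide that closes by intramolecular Wittig olefination onto the ortho aldehyde, which forms both pyranone rings with the necessarily cis double bond at a temperature below that at which the 1,5-diene could undergo Cope or retro-Diels–Alder reactions.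

**Compound list**
1 | (R)-(2-methyloxiran-2-yl)methanol ((R)-2-methylglycidol) | OC[C@]1(C)CO1 | starting material
2 | (S)-2-methyloxirane-2-carbaldehyde | O=C[C@]1(C)CO1 | intermediate
3 | (R)-2-ethynyl-2-methyloxirane | C#C[C@]1(C)CO1 | intermediate
4 | 2,6-dimethoxybenzaldehyde | COc1cccc(OC)c1C=O | starting material
5 | iodo(3-methyl-4-oxidobuta-1,2-dien-1-yl)indium (allenylindium alkoxide, axial configuration as in the SMILES) | CC(C[O-])=[C@@]=C[In+]I | intermediate (not isolated)
6 | (1R,2S)-1-(2,6-dimethoxyphenyl)-2-ethynyl-2-methylpropane-1,3-diol | C#C[C@@](C)(CO)[C@@H](O)c1c(OC)cccc1OC | intermediate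
7 | (2S,3R)-3-(2,6-dimethoxyphenyl)-2-ethynyl-3-hydroxy-2-methylpropyl trifluoromethanesulfonate | C#C[C@@](C)(COS(=O)(=O)C(F)(F)F)[C@@H](O)c1c(OC)cccc1OC | intermediate (not isolated)
8 | (2S,3R)-3-(2,6-dimethoxyphenyl)-2-ethynyl-2-methyl-3-[(triethylsilyl)oxy]propyl trifluoromethanesulfonate | C#C[C@@](C)(COS(=O)(=O)C(F)(F)F)[C@@H](O[Si](CC)(CC)CC)c1c(OC)cccc1OC | intermediate
9 | trimethyl(2-methylprop-2-en-1-yl)silane | C=C(C)C[Si](C)(C)C | starting material
10 | [2-methyl-1-(trimethylsilyl)allyl]magnesium bromide (drawn with magnesium on the CH2 terminus) | CC(=C[Si](C)(C)C)C[Mg]Br | intermediate (not isolated)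
11 | triethyl{[(1R,2R)-1-(2,6-dimethoxyphenyl)-2-ethynyl-2,5-dimethyl-6-(trimethylsilyl)hex-5-en-1-yl]oxy}silane (E/Z mixture at the vinylsilane; present in the flask as its bromomagnesium acetylide) | C#C[C@@](C)(CCC(C)=C[Si](C)(C)C)[C@@H](O[Si](CC)(CC)CC)c1c(OC)cccc1OC | intermediate (not isolated)
12 | 2-[(1R,6S)-6-ethynyl-3,6-dimethylcyclohex-2-en-1-yl]-1,3-dimethoxybenzene (aryl cis to ethynyl) | C#C[C@@]1(C)CCC(C)=C[C@H]1c1c(OC)cccc1OC | intermediate
13 | 2-iodo-1,3-dimethoxybenzene | COc1cccc(OC)c1I | starting material
14 | chlorobis(cyclopentadienyl)zirconium (E)-alkenyl derived from 12 (ring configuration as in 12; cyclopentadienyl ligands drawn as σ-bonded rings) | C1=CC(C=C1)[Zr](Cl)(C1C=CC=C1)/C=C/[C@@]1(C)CCC(C)=C[C@H]1c1c(OC)cccc1OC | intermediate (not isolated)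
15 | 2-{(1R,6R)-6-[(E)-2-(2,6-dimethoxyphenyl)ethenyl]-3,6-dimethylcyclohex-2-en-1-yl}-1,3-dimethoxybenzene | COc1cccc(OC)c1/C=C/[C@@]1(C)CCC(C)=C[C@H]1c1c(OC)cccc1OC | intermediate
16 | 2-{(E)-2-[(1R,2R)-2-(2-hydroxy-6-methoxyphenyl)-1,4-dimethylcyclohex-3-en-1-yl]ethenyl}-3-methoxyphenol | COc1cccc(O)c1/C=C/[C@@]1(C)CCC(C)=C[C@H]1c1c(O)cccc1OC | intermediate
17 | 3-{(E)-2-[(1R,2R)-2-(3-formyl-2-hydroxy-6-methoxyphenyl)-1,4-dimethylcyclohex-3-en-1-yl]ethenyl}-2-hydroxy-4-methoxybenzaldehyde | COc1ccc(C=O)c(O)c1/C=C/[C@@]1(C)CCC(C)=C[C@H]1c1c(OC)ccc(C=O)c1O | intermediate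
18 | 7-methoxy-8-{(E)-2-[(1R,2R)-2-(7-methoxy-2-oxo-2H-chromen-8-yl)-1,4-dimethylcyclohex-3-en-1-yl]ethenyl}-2H-chromen-2-one | COc1ccc2ccc(=O)oc2c1/C=C/[C@@]1(C)CCC(C)=C[C@H]1c1c(OC)ccc2ccc(=O)oc12 | target

**Step count and risks**
Total step count: 9. Longest linear sequence: 9 steps (1 to 18); 4, 9 and 13 are purchased.

Steps most likely to fail:

Step 5. The allyl metal may couple through its silicon-bearing terminus (which would lead to the double-bond regioisomer), the nucleophile may cleave the triflate at sulfur, and facial discrimination at the benzylic cation may be incomplete. The fallback sets out from 11 and comes back at 12. The annulation is divided into separate operations: the coupling stage is quenched and 11 is isolated and purified from any α-coupled isomer. Bu4NF buffered with AcOH then removes the triethylsilyl group to give the carbinol (1R,2R)-1-(2,6-dimethoxyphenyl)-2-ethynyl-2,5-dimethyl-6-(trimethylsilyl)hex-5-en-1-ol F1. F1 is cyclised with a catalytic confined chiral Brønsted acid (an imidodiphosphorimidate) in a non-polar solvent at low temperature. The chiral counter-anion paired with the benzylic cation, and not the substrate alone, then selects the face (asymmetric counter-anion-directed cation–olefin cyclisation); the matched catalyst enantiomer is chosen.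

Step 3. Chirality transfer may erode through racemisation of the allenylmetal, and addition to the hindered, electron-rich aldehyde may be slow enough for the allenylindium to be protonated. The fallback sets out from 3 and comes back at 6. Copper-catalysed SN2′ borylation of the propargylic epoxide (CuCl, a bisphosphine, B2pin2, catalytic NaOtBu, MeOH, THF) gives the isolable, configurationally stable allenylboronate 2-methyl-4-(4,4,5,5-tetramethyl-1,3,2-dioxaborolan-2-yl)buta-2,3-dien-1-ol F2. F2 is then heated with 4 (toluene, 40 °C, optionally with a phosphoric acid catalyst), so that propargylation runs through a closed chair transition state and gives 6.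

Step 4. Sulfonylation may lose chemoselectivity (a benzylic triflate would ionise at once), and the hydroxy triflate may fragment or close to an oxetane before it is silylated. The fallback sets out from 6 and comes back at 12. Both hydroxyls are tied up in one operation as the cyclic sulfate (4R,5S)-4-(2,6-dimethoxyphenyl)-5-ethynyl-5-methyl-1,3,2-dioxathiane 2,2-dioxide F3 (SO2Cl2, Et3N, CH2Cl2, −78 °C). F3 serves as the 1,3-dielectrophile: 10 with Li2CuCl4 opens it at the CH2–O carbon to give the alkyl sulfate (1R,2R)-1-(2,6-dimethoxyphenyl)-2-ethynyl-2,5-dimethyl-6-(trimethylsilyl)hex-5-en-1-yl hydrogen sulfate F4 (as its magnesium salt). Acidification then ionises the benzylic sulfate and the vinylsilane closes the ring to 12.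

Further compounds
F1 | step 5 | (1R,2R)-1-(2,6-dimethoxyphenyl)-2-ethynyl-2,5-dimethyl-6-(trimethylsilyl)hex-5-en-1-ol | C#C[C@@](C)(CCC(C)=C[Si](C)(C)C)[C@@H](O)c1c(OC)cccc1OC
F2 | step 3 | 2-methyl-4-(4,4,5,5-tetramethyl-1,3,2-dioxaborolan-2-yl)buta-2,3-dien-1-ol (axial configuration as in the SMILES) | CC(CO)=[C@@]=CB1OC(C)(C)C(C)(C)O1
F3 | step 4 | (4R,5S)-4-(2,6-dimethoxyphenyl)-5-ethynyl-5-methyl-1,3,2-dioxathiane 2,2-dioxide | C#C[C@@]1(C)COS(=O)(=O)O[C@H]1c1c(OC)cccc1OC
F4 | step 4 | (1R,2R)-1-(2,6-dimethoxyphenyl)-2-ethynyl-2,5-dimethyl-6-(trimethylsilyl)hex-5-en-1-yl hydrogen sulfate | C#C[C@@](C)(CCC(C)=C[Si](C)(C)C)[C@@H](OS(=O)(=O)O)c1c(OC)cccc1OC
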